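The quinone ring of the target carries the amide nitrogen at C2, the trienyl chain para to it at C5 and chlorine at the neighbouring C6. This is the pattern left when the C4 alkenyl group of a 2-amido-4-hydroxy-5,6-epoxycyclohex-2-enone moves to C5 and the epoxide oxygen at C6 is exchanged for chloride. One operation therefore turns an epoxyquinol, whose propenyl group lies anti to the epoxide C5–O bond, into the fully substituted chlorohydroquinone, forming C5–C(alkenyl) and C6–Cl and aromatising the ring. The precursor is built from 2,5-dimethoxyaniline, already acylated with the (6R)-dienoic acid, and carries a silyl-protected three-carbon alkenyl handle for the later triene.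

Key step: step 15

Assumption: the three ring stereocentres of the epoxyquinol vanish in step 15, so its core is carried as a racemate; with the (6R) chain, compounds 17, 23, 24 and 25 are pairs of diastereomers, one of each pair being drawn. Ring atoms are numbered C1(=O), C2–N, C3–H, C4, C5, C6 throughout.

Step 1
Reactants: 1 (R)-4-benzyl-1,3-oxazolidin-2-one; 2 hexanoyl chloride
Product: 3 (4R)-4-benzyl-3-hexanoyl-1,3-oxazolidin-2-one
Conditions: n-BuLi, THF, −78 °C; then 2, −78 → 0 °C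
Reagents that add atoms: none
Why: N-acylation of the lithiated oxazolidinone by an acid chloride is the standard loading of an Evans auxiliary and does not touch its stereocentre.

Step 2
Reactants: 3 (4R)-4-benzyl-3-hexanoyl-1,3-oxazolidin-2-one
Product: 4 (4R)-4-benzyl-3-[(2R)-2-methylhexanoyl]-1,3-oxazolidin-2-one
Conditions: NaN(SiMe3)2, THF, −78 °C; then MeI, −78 → −40 °C
Reagents that add atoms: iodomethane, CI
Why: Evans asymmetric alkylation, in which the chelated sodium Z-enolate is shielded on one face by the benzyl group of the (R)-auxiliary, so iodomethane enters from the other face and sets the new centre as R.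

Step 3
Reactants: 4 (4R)-4-benzyl-3-[(2R)-2-methylhexanoyl]-1,3-oxazolidin-2-one
Product: 5 (2R)-2-methylhexan-1-ol
Conditions: LiBH4, H2O (1 equiv), Et2O, 0 °C
Reagents that add atoms: none
Why: Hydride reduction of the exocyclic imide carbonyl releases the primary alcohol without epimerising the α-centre and returns the auxiliary.

Step 4
Reactants: 5 (2R)-2-methylhexan-1-ol; 6 ethyl 2-(triphenylphosphoranylidene)propanoate
Product: 8 ethyl (2E,4R)-2,4-dimethyloct-2-enoate, via (2R)-2-methylhexanal 7 (not isolated)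
Conditions: TEMPO (cat.), PhI(OAc)2, CH2Cl2, rt; then 6, rt
Reagents that add atoms: none
Why: Oxoammonium (TEMPO) oxidation under non-basic conditions gives the configurationally labile aldehyde, which is trapped at once in a Wittig reaction whose stabilised ylide favours the E-trisubstituted enoate, the C4 centre being carried over unchanged.

Step 5
Reactants: 8 ethyl (2E,4R)-2,4-dimethyloct-2-enoate
Product: 9 (2E,4R)-2,4-dimethyloct-2-en-1-ol
Conditions: i-Bu2AlH, CH2Cl2, −78 °C; aq. potassium sodium tartrate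
Reagents that add atoms: none
Why: 1,2-Reduction of the conjugated ester by the aluminium hydride gives the allylic alcohol with alkene geometry and the C4 centre intact.

Step 6
Reactants: 9 (2E,4R)-2,4-dimethyloct-2-en-1-ol; 6 ethyl 2-(triphenylphosphoranylidene)propanoate
Product: 11 ethyl (2E,4E,6R)-2,4,6-trimethyldeca-2,4-dienoate, via (2E,4R)-2,4-dimethyloct-2-enal 10 (not isolated)
Conditions: MnO2, 6, toluene, 80 °C
Reagents that add atoms: none
Why: Tandem allylic oxidation–Wittig olefination, in which MnO2 oxidises only the allylic alcohol and the enal is intercepted by the stabilised ylide to give the second E-trisubstituted alkene.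

Step 7
Reactants: 11 ethyl (2E,4E,6R)-2,4,6-trimethyldeca-2,4-dienoate
Product: 12 (2E,4E,6R)-2,4,6-trimethyldeca-2,4-dienoic acid
Conditions: LiOH, THF/MeOH/H2O, 50 °C; then aq. HCl
Reagents that add atoms: lithium hydroxide, [Li+].[OH-]
Why: Saponification of the ethyl ester, the α-methyl dienoate resisting conjugate addition and having no epimerisable centre next to the carbonyl.

Step 8
Reactants: 12 (2E,4E,6R)-2,4,6-trimethyldeca-2,4-dienoic acid; 13 2,5-dimethoxyaniline
Product: 15 (2E,4E,6R)-N-(2,5-dimethoxyphenyl)-2,4,6-trimethyldeca-2,4-dienamide, via acid chloride 14 (not isolated)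
Conditions: (COCl)2, DMF (cat.), CH2Cl2, 0 °C → rt; then 13, pyridine, CH2Cl2, 0 °C
Reagents that add atoms: none
Why: Acid chloride formation followed by N-acylation of the aniline is reliable for a hindered α-methyl unsaturated acid and leaves the diene geometry untouched.

Step 9
Reactants: 15 (2E,4E,6R)-N-(2,5-dimethoxyphenyl)-2,4,6-trimethyldeca-2,4-dienamide
Product: 16 (2E,4E,6R)-N-(6,6-dimethoxy-3-oxocyclohexa-1,4-dien-1-yl)-2,4,6-trimethyldeca-2,4-dienamide
Conditions: PhI(OAc)2, MeOH, 0 °C → rt; aq. NaHCO3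
Reagents that add atoms: methanol, CO; water, O
Why: Hypervalent-iodine oxidative dearomatisation of the para-dimethoxyarene, in which methanol is captured at the carbon ortho to nitrogen while the oxocarbenium ion at the remote carbon, stabilised as a vinylogous N-acyliminium ion, is hydrolysed, so the ketal ends up beside the amide and the free ketone para to it.

Step 10
Reactants: 16 (2E,4E,6R)-N-(6,6-dimethoxy-3-oxocyclohexa-1,4-dien-1-yl)-2,4,6-trimethyldeca-2,4-dienamide
Product: 17 (2E,4E,6R)-N-(2,2-dimethoxy-5-oxo-7-oxabicyclo[4.1.0]hept-3-en-3-yl)-2,4,6-trimethyldeca-2,4-dienamide (cis-fused epoxide, racemic core)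
Conditions: H2O2 (30% aq.), K2CO3, THF/H2O, 0 °C
Reagents that add atoms: hydrogen peroxide, OO
Why: Weitz–Scheffer nucleophilic epoxidation attacks only the unsubstituted enone alkene, the amido-bearing alkene being a deactivated vinylogous imide and the dienamide too electron-rich, and ring closure gives the cis-fused epoxide without facial bias, which is acceptable because the core is used as a racemate.

Step 11
Reactants: 18 prop-2-yn-1-ol
Product: 19 tert-butyl(diphenyl)(prop-2-yn-1-yloxy)silane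
Conditions: t-BuPh2SiCl, imidazole, CH2Cl2, rt
Reagents that add atoms: tert-butyl(chloro)diphenylsilane, CC(C)(C)[Si](Cl)(c1ccccc1)c1ccccc1
Why: Imidazole-promoted silylation of the primary alcohol installs a silyl ether that is inert to organolithiums, BF3 and brief exposure to HCl.

Step 12
Reactants: 19 tert-butyl(diphenyl)(prop-2-yn-1-yloxy)silane
Product: 21 tert-butyl{[(2E)-3-iodoprop-2-en-1-yl]oxy}diphenylsilane, via alkenylzirconocene chloride 20 (not isolated)
Conditions: Cp2Zr(H)Cl, THF, rt; then I2, 0 °C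
Reagents that add atoms: iodine, II
Why: Schwartz hydrozirconation adds Zr–H syn with zirconium at the terminal carbon and iodinolysis of the C–Zr bond proceeds with retention, which fixes the E geometry.

Step 13
Reactants: 17 (2E,4E,6R)-N-(2,2-dimethoxy-5-oxo-7-oxabicyclo[4.1.0]hept-3-en-3-yl)-2,4,6-trimethyldeca-2,4-dienamide; 21 tert-butyl{[(2E)-3-iodoprop-2-en-1-yl]oxy}diphenylsilane
Product: 23 (2E,4E,6R)-N-[5-hydroxy-2,2-dimethoxy-5-[(E)-3-(tert-butyldiphenylsilyloxy)prop-1-enyl]-7-oxabicyclo[4.1.0]hept-3-en-3-yl]-2,4,6-trimethyldeca-2,4-dienamide (hydroxyl cis to the epoxide), via alkenyllithium 22 (not isolated)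
Conditions: 21 (2.4 equiv), t-BuLi (4.8 equiv), Et2O, −78 °C; then 17, THF, −78 °C; aq. NH4Cl
Reagents that add atoms: none
Why: Iodine–lithium exchange keeps the E geometry, the first equivalent of the alkenyllithium removes the amide proton, and the second adds 1,2 to the ketone from the face anti to the epoxide oxygen, so the new tertiary hydroxyl is cis to the epoxide.

Step 14
Reactants: 23 (2E,4E,6R)-N-[5-hydroxy-2,2-dimethoxy-5-[(E)-3-(tert-butyldiphenylsilyloxy)prop-1-enyl]-7-oxabicyclo[4.1.0]hept-3-en-3-yl]-2,4,6-trimethyldeca-2,4-dienamide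
Product: 24 (2E,4E,6R)-N-[5-hydroxy-2-oxo-5-[(E)-3-(tert-butyldiphenylsilyloxy)prop-1-enyl]-7-oxabicyclo[4.1.0]hept-3-en-3-yl]-2,4,6-trimethyldeca-2,4-dienamide (hydroxyl cis to the epoxide)
Conditions: montmorillonite K10 clay (acidic aluminosilicate, idealised Al2Si4O10(OH)2·nH2O), CH2Cl2, rt
Reagents that add atoms: water, O
Why: Mild solid-acid ketal hydrolysis unmasks the C1 ketone without ionising the tertiary allylic alcohol or opening the epoxide.

Step 15
Reactants: 24 (2E,4E,6R)-N-[5-hydroxy-2-oxo-5-[(E)-3-(tert-butyldiphenylsilyloxy)prop-1-enyl]-7-oxabicyclo[4.1.0]hept-3-en-3-yl]-2,4,6-trimethyldeca-2,4-dienamide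
Product: 27 (2E,4E,6R)-N-[3-chloro-2,5-dihydroxy-4-[(E)-3-(tert-butyldiphenylsilyloxy)prop-1-enyl]phenyl]-2,4,6-trimethyldeca-2,4-dienamide, via hydroxy-enedione 25 (not isolated), via amidoquinone 26 (not isolated)
Conditions: BF3·OEt2 (3 equiv), CH2Cl2, −78 → −20 °C; then HCl (4 M in 1,4-dioxane), −20 → 0 °C; aq. Na2S2O4 work-up under Ar
Reagents that add atoms: hydrogen chloride, Cl
Why: Proposed new method: BF3 bound to the epoxide oxygen weakens the C5–O bond (C5 is β to the C1 ketone, C6 is α and keeps its oxygen), and the C4 alkenyl group, antiperiplanar to that bond because the C4 hydroxyl is cis to the epoxide, shifts to C5 while the carbinol oxygen becomes the C4 ketone, giving hydroxy-enedione 25. The C5–H of 25 is α to the new ketone and allylic, so enolisation and acid-promoted loss of the boron-bound C6 oxygen give amidoquinone 26; HCl then protonates the more basic C4 carbonyl (a vinylogous amide through N–C2=C3), chloride adds at C6 and enolisation aromatises the ring. The closest known reaction types are the Lewis-acid semipinacol rearrangement of 2,3-epoxy alcohols with alkenyl migration and the 1,4-addition of HCl to benzoquinones, which have not been run as one cascade on an epoxyquinol. No ring is closed and no stereocentre is formed; the three core stereocentres disappear, so both core enantiomers converge. The step needs alkenyl migration instead of acyl shift (ring contraction), ionisation of the C4 hydroxyl or halide opening of the epoxide, and chloride at C6 instead of C3 or the side-chain terminus: the anti alignment with the push of the C4 oxygen and the late addition of chloride secure the first, while the amide nitrogen, which makes C3 the nucleophilic carbon of an enamide, and the bulky silyloxymethyl group on the alkene terminus secure the second.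

Step 16
Reactants: 27 (2E,4E,6R)-N-[3-chloro-2,5-dihydroxy-4-[(E)-3-(tert-butyldiphenylsilyloxy)prop-1-enyl]phenyl]-2,4,6-trimethyldeca-2,4-dienamide
Product: 28 (2E,4E,6R)-N-[3-chloro-2,5-bis(methoxymethoxy)-4-[(E)-3-(tert-butyldiphenylsilyloxy)prop-1-enyl]phenyl]-2,4,6-trimethyldeca-2,4-dienamide
Conditions: MeOCH2Cl, i-Pr2NEt, Bu4NI (cat.), CH2Cl2, 0 → 40 °C, Ar
Reagents that add atoms: chloromethyl methyl ether, COCCl
Why: O-Alkylation of both phenols with the chloromethyl ether and a hindered amine base masks the air-sensitive hydroquinone as acetals, the amide N–H being too weakly acidic to react.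

Step 17
Reactants: 28 (2E,4E,6R)-N-[3-chloro-2,5-bis(methoxymethoxy)-4-[(E)-3-(tert-butyldiphenylsilyloxy)prop-1-enyl]phenyl]-2,4,6-trimethyldeca-2,4-dienamide
Product: 29 (2E,4E,6R)-N-[3-chloro-4-[(E)-3-hydroxyprop-1-enyl]-2,5-bis(methoxymethoxy)phenyl]-2,4,6-trimethyldeca-2,4-dienamide
Conditions: Bu4NF, AcOH, THF, 0 °C → rt
Reagents that add atoms: none
Why: Fluoride-induced desilylation under acetic acid buffering frees the primary allylic alcohol and leaves the aryl acetals and the amide alone.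

Step 18
Reactants: 29 (2E,4E,6R)-N-[3-chloro-4-[(E)-3-hydroxyprop-1-enyl]-2,5-bis(methoxymethoxy)phenyl]-2,4,6-trimethyldeca-2,4-dienamide
Product: 30 (2E,4E,6R)-N-[3-chloro-2,5-bis(methoxymethoxy)-4-[(E)-3-oxoprop-1-enyl]phenyl]-2,4,6-trimethyldeca-2,4-dienamide
Conditions: MnO2, CH2Cl2, rt
Reagents that add atoms: none
Why: MnO2 oxidises the cinnamyl-type allylic alcohol selectively to the E-enal.

Step 19
Reactants: 31 cyclopentane-1,3-dione
Product: 32 2-(hydroxyimino)cyclopentane-1,3-dione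
Conditions: NaNO2, aq. HCl, 0 °C
Reagents that add atoms: sodium nitrite, [Na+].[O-]N=O
Why: Nitrosation of the active methylene of the 1,3-dione gives the C-nitroso compound, which tautomerises to the oxime.

Step 20
Reactants: 32 2-(hydroxyimino)cyclopentane-1,3-dione
Product: 33 2-amino-3-hydroxycyclopent-2-en-1-one hydrochloride
Conditions: H2 (1 atm), 10% Pd/C, HCl, MeOH, rt
Reagents that add atoms: hydrogen chloride, Cl
Why: Catalytic hydrogenation of the oxime gives the primary amine, trapped as its hydrochloride in the stable enol form.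

Step 21
Reactants: 34 ethyl (2E)-4-(diethoxyphosphoryl)but-2-enoate (triethyl 4-phosphonocrotonate)
Product: 35 (2E)-4-(diethoxyphosphoryl)but-2-enoic acid
Conditions: LiOH (1 equiv), THF/H2O, 0 °C; then aq. HCl
Reagents that add atoms: lithium hydroxide, [Li+].[OH-]
Why: Selective saponification, the carboxylic ester being hydrolysed far faster than the phosphonate esters at 0 °C.

Step 22
Reactants: 35 (2E)-4-(diethoxyphosphoryl)but-2-enoic acid; 33 2-amino-3-hydroxycyclopent-2-en-1-one hydrochloride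
Product: 37 diethyl [(2E)-4-[(2-hydroxy-5-oxocyclopent-1-en-1-yl)amino]-4-oxobut-2-en-1-yl]phosphonate, via mixed anhydride 36 (not isolated)
Conditions: i-BuOCOCl, N-methylmorpholine, THF, −20 °C; then 33, N-methylmorpholine, DMF, −20 °C → rt
Reagents that add atoms: none
Why: Mixed carbonic anhydride amidation acylates the enaminone nitrogen, and the weak base avoids deprotonation at the phosphonate carbon.

Step 23
Reactants: 30 (2E,4E,6R)-N-[3-chloro-2,5-bis(methoxymethoxy)-4-[(E)-3-oxoprop-1-enyl]phenyl]-2,4,6-trimethyldeca-2,4-dienamide; 37 diethyl [(2E)-4-[(2-hydroxy-5-oxocyclopent-1-en-1-yl)amino]-4-oxobut-2-en-1-yl]phosphonate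
Product: 38 (2E,4E,6R)-N-[3-chloro-4-[(1E,3E,5E)-7-[(2-hydroxy-5-oxocyclopent-1-en-1-yl)amino]-7-oxohepta-1,3,5-trien-1-yl]-2,5-bis(methoxymethoxy)phenyl]-2,4,6-trimethyldeca-2,4-dienamide
Conditions: 37 (2 equiv), LiN(SiMe3)2 (6 equiv), THF/DMPU, −78 → 0 °C; then 30, −78 → 0 °C; aq. NH4Cl
Reagents that add atoms: none
Why: Vinylogous Horner–Wadsworth–Emmons olefination, in which the phosphonate carbanion formed after removal of the enol and amide protons adds to the enal and elimination of phosphate gives the thermodynamically favoured E alkene, completing the all-E triene.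

Step 24
Reactants: 38 (2E,4E,6R)-N-[3-chloro-4-[(1E,3E,5E)-7-[(2-hydroxy-5-oxocyclopent-1-en-1-yl)amino]-7-oxohepta-1,3,5-trien-1-yl]-2,5-bis(methoxymethoxy)phenyl]-2,4,6-trimethyldeca-2,4-dienamide
Product: 39 (2E,4E,6R)-N-[3-chloro-2,5-dihydroxy-4-[(1E,3E,5E)-7-[(2-hydroxy-5-oxocyclopent-1-en-1-yl)amino]-7-oxohepta-1,3,5-trien-1-yl]phenyl]-2,4,6-trimethyldeca-2,4-dienamide
Conditions: HCl (MeOH), THF, 0 °C → rt, Ar
Reagents that add atoms: none
Why: Acid-catalysed transacetalisation of the two aryl methoxymethyl ethers to methanol frees the hydroquinone, the conjugated amides and the enol being stable to dilute acid.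

Step 25
Reactants: 39 (2E,4E,6R)-N-[3-chloro-2,5-dihydroxy-4-[(1E,3E,5E)-7-[(2-hydroxy-5-oxocyclopent-1-en-1-yl)amino]-7-oxohepta-1,3,5-trien-1-yl]phenyl]-2,4,6-trimethyldeca-2,4-dienamide
Product: 40 chinikomycin B, (2E,4E,6R)-N-[5-chloro-4-[(1E,3E,5E)-7-[(2-hydroxy-5-oxocyclopent-1-en-1-yl)amino]-7-oxohepta-1,3,5-trien-1-yl]-3,6-dioxocyclohexa-1,4-dien-1-yl]-2,4,6-trimethyldeca-2,4-dienamide
Conditions: Ag2O, MgSO4, Et2O/THF, rt
Reagents that add atoms: none
Why: Mild two-electron oxidation of the hydroquinone by Ag2O gives the quinone without touching the polyene chains.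

Compound list
1 | (R)-4-benzyl-1,3-oxazolidin-2-one | O=C1N[C@H](Cc2ccccc2)CO1 | starting material
2 | hexanoyl chloride | CCCCCC(Cl)=O | starting material
3 | (4R)-4-benzyl-3-hexanoyl-1,3-oxazolidin-2-one | CCCCCC(=O)N1[C@H](Cc2ccccc2)COC1=O | intermediate
4 | (4R)-4-benzyl-3-[(2R)-2-methylhexanoyl]-1,3-oxazolidin-2-one | CCCC[C@@H](C)C(=O)N1[C@H](Cc2ccccc2)COC1=O | intermediate
5 | (2R)-2-methylhexan-1-ol | CCCC[C@@H](C)CO | intermediate
6 | ethyl 2-(triphenylphosphoranylidene)propanoate | CCOC(=O)C(C)=P(c1ccccc1)(c1ccccc1)c1ccccc1 | starting material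
7 | (2R)-2-methylhexanal | CCCC[C@@H](C)C=O | intermediate
8 | ethyl (2E,4R)-2,4-dimethyloct-2-enoate | CCCC[C@@H](C)/C=C(\C)C(=O)OCC | intermediate
9 | (2E,4R)-2,4-dimethyloct-2-en-1-ol | CCCC[C@@H](C)/C=C(\C)CO | intermediate
10 | (2E,4R)-2,4-dimethyloct-2-enal | CCCC[C@@H](C)/C=C(\C)C=O | intermediate
11 | ethyl (2E,4E,6R)-2,4,6-trimethyldeca-2,4-dienoate | CCCC[C@@H](C)/C=C(C)/C=C(\C)C(=O)OCC | intermediate
12 | (2E,4E,6R)-2,4,6-trimethyldeca-2,4-dienoic acid | CCCC[C@@H](C)/C=C(C)/C=C(\C)C(=O)O | intermediate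
13 | 2,5-dimethoxyaniline | COc1ccc(OC)c(N)c1 | starting material
14 | (2E,4E,6R)-2,4,6-trimethyldeca-2,4-dienoyl chloride | CCCC[C@@H](C)/C=C(C)/C=C(\C)C(Cl)=O | intermediate
15 | (2E,4E,6R)-N-(2,5-dimethoxyphenyl)-2,4,6-trimethyldeca-2,4-dienamide | CCCC[C@@H](C)/C=C(C)/C=C(\C)C(=O)Nc1cc(OC)ccc1OC | intermediate
16 | (2E,4E,6R)-N-(6,6-dimethoxy-3-oxocyclohexa-1,4-dien-1-yl)-2,4,6-trimethyldeca-2,4-dienamide | CCCC[C@@H](C)/C=C(C)/C=C(\C)C(=O)NC1=CC(=O)C=CC1(OC)OC | intermediate
17 | (2E,4E,6R)-N-(2,2-dimethoxy-5-oxo-7-oxabicyclo[4.1.0]hept-3-en-3-yl)-2,4,6-trimethyldeca-2,4-dienamide (cis-fused epoxide, racemic core, one core enantiomer drawn) | CCCC[C@@H](C)/C=C(C)/C=C(\C)C(=O)NC1=CC(=O)[C@@H]2O[C@@H]2C1(OC)OC | intermediate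
18 | prop-2-yn-1-ol | C#CCO | starting material
19 | tert-butyl(diphenyl)(prop-2-yn-1-yloxy)silane | C#CCO[Si](c1ccccc1)(c1ccccc1)C(C)(C)C | intermediate
20 | chloro[(E)-3-(tert-butyldiphenylsilyloxy)prop-1-enyl]zirconocene (Cp rings drawn σ-bonded) | Cl[Zr](/C=C/CO[Si](c1ccccc1)(c1ccccc1)C(C)(C)C)(C1C=CC=C1)C1C=CC=C1 | intermediate
21 | tert-butyl{[(2E)-3-iodoprop-2-en-1-yl]oxy}diphenylsilane | I/C=C/CO[Si](c1ccccc1)(c1ccccc1)C(C)(C)C | intermediate
22 | (E)-3-(tert-butyldiphenylsilyloxy)prop-1-enyllithium | [Li]/C=C/CO[Si](c1ccccc1)(c1ccccc1)C(C)(C)C | intermediate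
23 | (2E,4E,6R)-N-[5-hydroxy-2,2-dimethoxy-5-[(E)-3-(tert-butyldiphenylsilyloxy)prop-1-enyl]-7-oxabicyclo[4.1.0]hept-3-en-3-yl]-2,4,6-trimethyldeca-2,4-dienamide (hydroxyl cis to the epoxide, racemic core, one core enantiomer drawn) | CCCC[C@@H](C)/C=C(C)/C=C(\C)C(=O)NC1=C[C@@](O)(/C=C/CO[Si](c2ccccc2)(c2ccccc2)C(C)(C)C)[C@@H]2O[C@@H]2C1(OC)OC | intermediate
24 | (2E,4E,6R)-N-[5-hydroxy-2-oxo-5-[(E)-3-(tert-butyldiphenylsilyloxy)prop-1-enyl]-7-oxabicyclo[4.1.0]hept-3-en-3-yl]-2,4,6-trimethyldeca-2,4-dienamide (hydroxyl cis to the epoxide, racemic core, one core enantiomer drawn) | CCCC[C@@H](C)/C=C(C)/C=C(\C)C(=O)NC1=C[C@@](O)(/C=C/CO[Si](c2ccccc2)(c2ccccc2)C(C)(C)C)[C@@H]2O[C@@H]2C1=O | intermediate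
25 | (2E,4E,6R)-N-[5-hydroxy-3,6-dioxo-4-[(E)-3-(tert-butyldiphenylsilyloxy)prop-1-enyl]cyclohex-1-en-1-yl]-2,4,6-trimethyldeca-2,4-dienamide (alkenyl and hydroxyl trans, racemic core, one core enantiomer drawn) | CCCC[C@@H](C)/C=C(C)/C=C(\C)C(=O)NC1=CC(=O)[C@@H](/C=C/CO[Si](c2ccccc2)(c2ccccc2)C(C)(C)C)[C@H](O)C1=O | intermediate
26 | (2E,4E,6R)-N-[3,6-dioxo-4-[(E)-3-(tert-butyldiphenylsilyloxy)prop-1-enyl]cyclohexa-1,4-dien-1-yl]-2,4,6-trimethyldeca-2,4-dienamide | CCCC[C@@H](C)/C=C(C)/C=C(\C)C(=O)NC1=CC(=O)C(/C=C/CO[Si](c2ccccc2)(c2ccccc2)C(C)(C)C)=CC1=O | intermediate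
27 | (2E,4E,6R)-N-[3-chloro-2,5-dihydroxy-4-[(E)-3-(tert-butyldiphenylsilyloxy)prop-1-enyl]phenyl]-2,4,6-trimethyldeca-2,4-dienamide | CCCC[C@@H](C)/C=C(C)/C=C(\C)C(=O)Nc1cc(O)c(/C=C/CO[Si](c2ccccc2)(c2ccccc2)C(C)(C)C)c(Cl)c1O | intermediate
28 | (2E,4E,6R)-N-[3-chloro-2,5-bis(methoxymethoxy)-4-[(E)-3-(tert-butyldiphenylsilyloxy)prop-1-enyl]phenyl]-2,4,6-trimethyldeca-2,4-dienamide | CCCC[C@@H](C)/C=C(C)/C=C(\C)C(=O)Nc1cc(OCOC)c(/C=C/CO[Si](c2ccccc2)(c2ccccc2)C(C)(C)C)c(Cl)c1OCOC | intermediate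
29 | (2E,4E,6R)-N-[3-chloro-4-[(E)-3-hydroxyprop-1-enyl]-2,5-bis(methoxymethoxy)phenyl]-2,4,6-trimethyldeca-2,4-dienamide | CCCC[C@@H](C)/C=C(C)/C=C(\C)C(=O)Nc1cc(OCOC)c(/C=C/CO)c(Cl)c1OCOC | intermediate
30 | (2E,4E,6R)-N-[3-chloro-2,5-bis(methoxymethoxy)-4-[(E)-3-oxoprop-1-enyl]phenyl]-2,4,6-trimethyldeca-2,4-dienamide | CCCC[C@@H](C)/C=C(C)/C=C(\C)C(=O)Nc1cc(OCOC)c(/C=C/C=O)c(Cl)c1OCOC | intermediate
31 | cyclopentane-1,3-dione | O=C1CCC(=O)C1 | starting material
32 | 2-(hydroxyimino)cyclopentane-1,3-dione | ON=C1C(=O)CCC1=O | intermediate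
33 | 2-amino-3-hydroxycyclopent-2-en-1-one hydrochloride | Cl.NC1=C(O)CCC1=O | intermediate
34 | ethyl (2E)-4-(diethoxyphosphoryl)but-2-enoate | CCOC(=O)/C=C/CP(=O)(OCC)OCC | starting material
35 | (2E)-4-(diethoxyphosphoryl)but-2-enoic acid | OC(=O)/C=C/CP(=O)(OCC)OCC | intermediate
36 | (2E)-4-(diethoxyphosphoryl)but-2-enoic isobutyl carbonic anhydride | CC(C)COC(=O)OC(=O)/C=C/CP(=O)(OCC)OCC | intermediate
37 | diethyl [(2E)-4-[(2-hydroxy-5-oxocyclopent-1-en-1-yl)amino]-4-oxobut-2-en-1-yl]phosphonate | CCOP(=O)(OCC)C/C=C/C(=O)NC1=C(O)CCC1=O | intermediate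
38 | (2E,4E,6R)-N-[3-chloro-4-[(1E,3E,5E)-7-[(2-hydroxy-5-oxocyclopent-1-en-1-yl)amino]-7-oxohepta-1,3,5-trien-1-yl]-2,5-bis(methoxymethoxy)phenyl]-2,4,6-trimethyldeca-2,4-dienamide | CCCC[C@@H](C)/C=C(C)/C=C(\C)C(=O)Nc1cc(OCOC)c(/C=C/C=C/C=C/C(=O)NC2=C(O)CCC2=O)c(Cl)c1OCOC | intermediate
39 | (2E,4E,6R)-N-[3-chloro-2,5-dihydroxy-4-[(1E,3E,5E)-7-[(2-hydroxy-5-oxocyclopent-1-en-1-yl)amino]-7-oxohepta-1,3,5-trien-1-yl]phenyl]-2,4,6-trimethyldeca-2,4-dienamide | CCCC[C@@H](C)/C=C(C)/C=C(\C)C(=O)Nc1cc(O)c(/C=C/C=C/C=C/C(=O)NC2=C(O)CCC2=O)c(Cl)c1O | intermediate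
40 | chinikomycin B | CCCC[C@@H](C)/C=C(C)/C=C(\C)C(=O)NC1=CC(=O)C(/C=C/C=C/C=C/C(=O)NC2=C(O)CCC2=O)=C(Cl)C1=O | target

Total step count: 25. Longest linear sequence: 19 steps (steps 1–10, 13–18 and 23–25).

Steps most likely to fail

Step 15. The rearranged enedione may enolise toward C6 before its C6 oxygen is expelled, so that the ring aromatises with that oxygen still attached and no quinone is left for chloride to add to. Ionisation of the doubly allylic C4 hydroxyl may also outrun epoxide activation. The fallback reaches the same chlorohydroquinone by known reactions and sets out from anilide 15. Electrophilic iodination para to the amide nitrogen (N-iodosuccinimide, cat. CF3CO2H, MeCN, 0 °C) should give (2E,4E,6R)-N-(4-iodo-2,5-dimethoxyphenyl)-2,4,6-trimethyldeca-2,4-dienamide F1. Negishi-type coupling of F1 with alkenylzirconocene chloride 20, generated from 19 as in step 12 (Pd(PPh3)4, ZnCl2, THF, rt), should give (2E,4E,6R)-N-[2,5-dimethoxy-4-[(E)-3-(tert-butyldiphenylsilyloxy)prop-1-enyl]phenyl]-2,4,6-trimethyldeca-2,4-dienamide F2. Oxidative demethylation of F2 with (NH4)2Ce(NO3)6 in MeCN/H2O at 0 °C should give amidoquinone 26, now isolated. Addition of HCl (1,4-dioxane, CH2Cl2, 0 °C), directed to C6 by the same vinylogous amide, comes back to the route at 27.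

Step 23. The triply deprotonated phosphonate may aggregate, or be quenched by proton transfer from the anilide N–H of the aldehyde, so that olefination stalls or the enal is consumed by side reactions. The fallback builds the chain with a neutral phosphonate and attaches the aminocyclopentenone last, setting out from aldehyde 30. Olefination with commercial phosphonate 34 (LiN(SiMe3)2, THF, −78 → 0 °C) should give ethyl (2E,4E,6E)-7-[2-chloro-3,6-bis(methoxymethoxy)-4-[[(2E,4E,6R)-2,4,6-trimethyldeca-2,4-dienoyl]amino]phenyl]hepta-2,4,6-trienoate F3. Saponification (LiOH, THF/MeOH/H2O, rt) should give the corresponding hepta-2,4,6-trienoic acid F4. Activation with i-BuOCOCl and N-methylmorpholine gives its isobutyl carbonic mixed anhydride F5, and acylation of amine hydrochloride 33 (N-methylmorpholine, DMF) comes back to the route at 38.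

Step 13. Addition may occur with poor facial selectivity, or the organolithium may be diverted by the base-sensitive epoxy ketone. Either leaves material with the hydroxyl trans to the epoxide, in which the alkenyl bond cannot align anti to the C5–O bond in step 15. The fallback reverses the order so that the hydroxyl itself directs the epoxide, and sets out from quinone monoketal 16. Addition of alkenyllithium 22 (from 21, t-BuLi, Et2O, −78 °C) to the ketone of 16 should give (2E,4E,6R)-N-[3-hydroxy-6,6-dimethoxy-3-[(E)-3-(tert-butyldiphenylsilyloxy)prop-1-enyl]cyclohexa-1,4-dien-1-yl]-2,4,6-trimethyldeca-2,4-dienamide F6. Ketal hydrolysis on montmorillonite K10 clay should give the para-quinol (2E,4E,6R)-N-[3-hydroxy-6-oxo-3-[(E)-3-(tert-butyldiphenylsilyloxy)prop-1-enyl]cyclohexa-1,4-dien-1-yl]-2,4,6-trimethyldeca-2,4-dienamide F7. Weitz–Scheffer epoxidation (H2O2, LiOH, THF/H2O, 0 °C) of the unsubstituted enone alkene, delivered syn to the hydrogen-bonding hydroxyl, comes back to the route at 24.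

Further compounds
F1 | step 15 | (2E,4E,6R)-N-(4-iodo-2,5-dimethoxyphenyl)-2,4,6-trimethyldeca-2,4-dienamide | CCCC[C@@H](C)/C=C(C)/C=C(\C)C(=O)Nc1cc(OC)c(I)cc1OC
F2 | step 15 | (2E,4E,6R)-N-[2,5-dimethoxy-4-[(E)-3-(tert-butyldiphenylsilyloxy)prop-1-enyl]phenyl]-2,4,6-trimethyldeca-2,4-dienamide | CCCC[C@@H](C)/C=C(C)/C=C(\C)C(=O)Nc1cc(OC)c(/C=C/CO[Si](c2ccccc2)(c2ccccc2)C(C)(C)C)cc1OC
F3 | step 23 | ethyl (2E,4E,6E)-7-[2-chloro-3,6-bis(methoxymethoxy)-4-[[(2E,4E,6R)-2,4,6-trimethyldeca-2,4-dienoyl]amino]phenyl]hepta-2,4,6-trienoate | CCCC[C@@H](C)/C=C(C)/C=C(\C)C(=O)Nc1cc(OCOC)c(/C=C/C=C/C=C/C(=O)OCC)c(Cl)c1OCOC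
F4 | step 23 | (2E,4E,6E)-7-[2-chloro-3,6-bis(methoxymethoxy)-4-[[(2E,4E,6R)-2,4,6-trimethyldeca-2,4-dienoyl]amino]phenyl]hepta-2,4,6-trienoic acid | CCCC[C@@H](C)/C=C(C)/C=C(\C)C(=O)Nc1cc(OCOC)c(/C=C/C=C/C=C/C(=O)O)c(Cl)c1OCOC
F5 | step 23 | isobutyl carbonic mixed anhydride of F4 | CCCC[C@@H](C)/C=C(C)/C=C(\C)C(=O)Nc1cc(OCOC)c(/C=C/C=C/C=C/C(=O)OC(=O)OCC(C)C)c(Cl)c1OCOC
F6 | step 13 | (2E,4E,6R)-N-[3-hydroxy-6,6-dimethoxy-3-[(E)-3-(tert-butyldiphenylsilyloxy)prop-1-enyl]cyclohexa-1,4-dien-1-yl]-2,4,6-trimethyldeca-2,4-dienamide (carbinol centre in both configurations) | CCCC[C@@H](C)/C=C(C)/C=C(\C)C(=O)NC1=CC(O)(/C=C/CO[Si](c2ccccc2)(c2ccccc2)C(C)(C)C)C=CC1(OC)OC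
F7 | step 13 | (2E,4E,6R)-N-[3-hydroxy-6-oxo-3-[(E)-3-(tert-butyldiphenylsilyloxy)prop-1-enyl]cyclohexa-1,4-dien-1-yl]-2,4,6-trimethyldeca-2,4-dienamide (carbinol centre in both configurations) | CCCC[C@@H](C)/C=C(C)/C=C(\C)C(=O)NC1=CC(O)(/C=C/CO[Si](c2ccccc2)(c2ccccc2)C(C)(C)C)C=CC1=O
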